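(All constants are invented; the flask was simulated.)

A charge of 2.0 mM of starting material meets 5.0 µM of free catalyst, with 8.00 mM of partner beside it. The cycle gives target and released group, but starting material also attacks target to give side product B, and released group attacks it to give side product A.

| setting | amber | teal | ochre | violet |
|---|---|---|---|---|
| starting material | 2.0 mM | 2.0 mM | 2.0 mM (fed, over 3.20 min) | 2.0 mM |
| partner | 8.00 mM | 8.00 mM | 8.00 mM | 8.00 mM |
| free catalyst | 5.0 µM | 5.0 µM | 5.0 µM | 5.0 µM |
| time | 4.0 min |  | 4.0 min | 4.0 min |
| remark | everything together in a closed stirred flask, run for 4.0 min | a single well-mixed tank run continuously and read at steady state, 4.0 min in it on average | all but starting material at the start; starting material goes in evenly over 3.20 min, the run ends at 4.0 min | a tube with plug flow, the mixed feed as stated, residence time 4.0 min |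

* the set-up with the highest amount of target at the outlet or at the end, in percent of the starting material put in ("none" if the first two lie within 2 percentage points) (amber / teal / ochre / violet / none)
* amount of target at the outlet or at the end, in percent of the starting material put in, amber
* amount of target at the outlet or at the end, in percent of the starting material put in, teal
* amount of target at the outlet or at the end, in percent of the starting material put in, ochre
* amount of target at the outlet or at the end, in percent of the starting material put in, violet

- in percentages every species weighs as the starting material in it: one side product B counts as two
- the stated concentrations are those of everything mixed, before any reaction; amounts are the same in each set-up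
- the feed brings no volume worth counting
- run time (amber): 4.0 min

    starting material + free catalyst → catalyst intermediate A (k1 = 25000 M⁻¹ s⁻¹)
    partner + catalyst intermediate A → catalyst intermediate B (k2 = 2.5 × 10⁵ M⁻¹ s⁻¹)
    catalyst intermediate B ⇌ released group + catalyst intermediate C (K3 = 0.048 M, k3 = 2100 s⁻¹)
    catalyst intermediate C → free catalyst + target (k4 = 22 s⁻¹)
    target + released group → side product A (k5 = 2.8 M⁻¹ s⁻¹)
    starting material + target → side product B (k6 = 29 M⁻¹ s⁻¹)

We draw amber's target curve by hand, with S for starting material and T for target. Catalyst intermediate C breaks down at 22 s⁻¹, slower than catalyst intermediate A is taken up at 2000 s⁻¹, so this breakdown is the rate-limiting step at high S. The cycle rate is the uptake rate, 25000 M⁻¹ s⁻¹ times S times the catalyst charge, divided by 1 + S/Sk, with the knee charge Sk = 0.880 mM. The curve starts at a slope of 4.58 mM min⁻¹. Half of S is gone by 0.244 min. Below Sk, each power of ten in S costs 0.307 min, so S reaches a hundredth near 0.916 min, earlier than the end.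

Halfway, side rate over cycle rate is a(1 − σ), with a = 0.496 and σ the side share, the part of the charge ending in side product B. Each side event takes 2 of S, and dropping the square of σ gives σ = 2a/(1 + 3a) = 39.9%.

After the knee, released group exceeds T by a fixed D = σ·S₀/2, where S₀ is the charge: 0.399 mM. So ln(1 + D/T) climbs straight at 0.0670 min⁻¹, and T sinks towards zero. Counted from the half time, this leaves 28.0% in amber, and violet's plug flow repeats that history.

In ochre the feed holds S near 0.0833 mM, less than Sk, so a drops to 0.232 and σ to 27.4%, and erosion from mid-feed leaves 41.8%. In teal S is low too; taking T at its full level, a is 0.464 and σ is 38.8%, and that overstates the side rate, because the erosion number, the constant for target with released group times the mean time times the charge, is 1.34, above 1. Setting what teal makes, (1 − σ)S₀, against what released group takes over the mean time, with released group put equal to T, leaves 39.9% in teal. By target left, we pick ochre.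

The forecast says 28% for amber and 28% for violet, 38% for teal and 46% for ochre, a figure that differs from ours, and picks ochre: slow feed, “so little side product B forms”.

The simulation gives 27.8% for amber, 27.8% for violet, 38.3% for teal and 46.6% for ochre, so ochre leads.

Side product B reads 41.1% in amber and 28.4% in ochre. Violet's neighbour carries 0.0085 mM of free catalyst, so a falls to 0.292 and σ to 31.1%, and the half time moves to 0.143 min. The same climb of the logarithm then leaves 31.1% of target. That neighbour ended with 30.1% of side product B and 31.8% of target.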